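**Retrosynthetic overview**

1. Germacrane numbering is used: ring A is the ten-membered carbocycle C1–C10, ring B the γ-lactone O–C12(=O)–C11–C7–C6; C13 is the methyl on C11, C14 the methyl on C10, C15 the CH2OH on C4. The C8 ester is attached last (Steglich), and C11–H comes from conjugate reduction of an 11(13)-methylene lactone.
2. Key disconnection: ring B is cut at C7–C11 and C6–O, back to 2-bromoacrylic acid and an all-cis cyclodecatrienol. The enabling feature is that C6 is allylic to the C4=C5 bond of ring A and adjacent to C7. The trienol therefore holds a C4=C5–C6=C7 diene inside ring A; carbopalladation at C7 turns it into a C6–C5–C4 allylpalladium, and the C12 carboxylate can reach only its C6 terminus through a five-membered ring. The C8 hydroxyl next to C7 steers the face.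
3. Ring A is made first, by Nozaki–Hiyama–Kishi closure of C7–C8 in an iodoalkyne aldehyde; C8 is then set by oxidation and asymmetric transfer hydrogenation, and the cis C6=C7 bond by zinc semi-reduction.
4. The open chain comes from triethyl phosphonoacetate: alkylation (C3–C1), Horner–Wadsworth–Emmons olefination (C4=C5 with C6≡C7), iodo-olefination (C1=C10) and oxirane opening (C9–C8).
5. Ring order: A (step 10), then B (step 14).

Key step: step 14

Step 1
Reactants: 1 triethyl phosphonoacetate; 2 2-(2-bromoethyl)-1,3-dioxolane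
Product: 3 ethyl 2-(diethoxyphosphoryl)-4-(1,3-dioxolan-2-yl)butanoate (racemic)
Conditions: NaH, DMF, 0 °C; then 2, 60 °C
Reagents that add atoms: none
Why: The sodium phosphonoacetate carbanion is C-alkylated by the primary bromide (SN2 alkylation of a stabilised carbanion), which attaches C3–C1 with C1 masked as the dioxolane; the new stereocentre is lost again in step 2.

Step 2
Reactants: 3; 4 3-(trimethylsilyl)prop-2-ynal
Product: 5 ethyl (2E)-2-[2-(1,3-dioxolan-2-yl)ethyl]-5-(trimethylsilyl)pent-2-en-4-ynoate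
Conditions: NaH, THF, 0 °C; then 4, −78 → 0 °C
Reagents that add atoms: none
Why: Horner–Wadsworth–Emmons olefination of an α-substituted phosphonoacetate should give mainly the (E)-enoate with the ester trans to the alkynyl group, which fixes C3 cis to C6 across C4=C5 as ring A requires.

Step 3
Reactants: 5
Product: 6 (2E)-2-[2-(1,3-dioxolan-2-yl)ethyl]-5-(trimethylsilyl)pent-2-en-4-yn-1-ol
Conditions: i-Bu2AlH (2.2 equiv), CH2Cl2, −78 °C; aq. KNa tartrate work-up
Reagents that add atoms: none
Why: i-Bu2AlH reduces the conjugated ester to the allylic alcohol (C15) by 1,2-hydride delivery and leaves the silylalkyne and the acetal untouched.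

Step 4
Reactants: 6
Product: 7 tert-butyl{[(2E)-2-[2-(1,3-dioxolan-2-yl)ethyl]-5-(trimethylsilyl)pent-2-en-4-yn-1-yl]oxy}dimethylsilane
Conditions: TBSCl, imidazole, DMF, rt
Reagents that add atoms: tert-butyldimethylsilyl chloride, CC(C)(C)[Si](C)(C)Cl
Why: Standard silylation of the primary allylic alcohol protects O15 until the last step.

Step 5
Reactants: 7
Product: 8 (4E)-4-{[(tert-butyldimethylsilyl)oxy]methyl}-7-(trimethylsilyl)hept-4-en-6-ynal
Conditions: PPTS (20 mol %), acetone/H2O 10:1, 50 °C
Reagents that add atoms: water, O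
Why: Mild acid-catalysed acetal hydrolysis frees the C1 aldehyde, while the primary TBS ether and the C-silyl group should survive PPTS.

Step 6
Reactants: 8
Product: 9 [(3E,7Z)-4-{[(tert-butyldimethylsilyl)oxy]methyl}-8-iodonona-3,7-dien-1-yn-1-yl]trimethylsilane
Conditions: EtPPh3I, n-BuLi, THF, 0 °C; I2, −78 °C; NaN(SiMe3)2, −20 °C; then 8, −78 °C
Reagents that add atoms: ethyltriphenylphosphonium iodide, CC[P+](c1ccccc1)(c1ccccc1)c1ccccc1.[I-]; iodine, II
Why: Wittig olefination with the α-iodo ylide (Zhao variant of the Stork–Zhao olefination) should give the (Z)-2-iodoalk-2-ene with iodine cis to the chain, which defines the ring-cis C1=C10 geometry once iodine is replaced with retention.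

Step 7
Reactants: 9
Product: 11 (3Z,7E)-7-{[(tert-butyldimethylsilyl)oxy]methyl}-3-methyl-10-(trimethylsilyl)deca-3,7-dien-9-yn-1-ol, via alkenyllithium 10 (not isolated)
Conditions: t-BuLi (2.1 equiv), Et2O, −78 °C; then oxirane, −78 °C → rt; H2O
Reagents that add atoms: oxirane, C1CO1
Why: Iodine–lithium exchange is faster than any addition to the enyne and retains the olefin geometry, and the alkenyllithium opens oxirane (SN2) to add C9 and C8 as a primary alcohol.

Step 8
Reactants: 11
Product: 12 (3Z,7E)-7-{[(tert-butyldimethylsilyl)oxy]methyl}-10-iodo-3-methyldeca-3,7-dien-9-yn-1-ol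
Conditions: N-iodosuccinimide, AgNO3 (10 mol %), DMF, rt, dark
Reagents that add atoms: N-iodosuccinimide, O=C1CCC(=O)N1I
Why: Silver-catalysed iododesilylation converts the alkynylsilane directly into the 1-iodoalkyne needed for chromium insertion without affecting the olefins or the alcohol.

Step 9
Reactants: 12
Product: 13 (3Z,7E)-7-{[(tert-butyldimethylsilyl)oxy]methyl}-10-iodo-3-methyldeca-3,7-dien-9-ynal
Conditions: Dess–Martin periodinane, NaHCO3, CH2Cl2, 0 °C; used at once
Reagents that add atoms: none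
Why: Buffered Dess–Martin oxidation gives the β,γ-unsaturated aldehyde under neutral conditions that should not move the C1=C10 bond into conjugation.

Step 10
Reactants: 13
Product: 15 rac-(4E,8Z)-5-{[(tert-butyldimethylsilyl)oxy]methyl}-9-methylcyclodeca-4,8-dien-2-yn-1-ol, via alkynylchromium dichloride 14 (not isolated)
Conditions: CrCl2 (6 equiv), NiCl2 (2 mol %), THF, 0.003 M, rt, slow addition of 13
Reagents that add atoms: none
Why: Nozaki–Hiyama–Kishi (Takai) reaction: divalent chromium inserts into the C(sp)–I bond and the alkynylchromium adds to the aldehyde without enolising it, the two cis olefins and high dilution favouring closure of the ten-membered ring (a closure known for ten-membered enyne carbinols); the C8 carbinol forms as a racemate and is corrected in steps 11 and 12.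

Step 11
Reactants: 15
Product: 16 (4E,8Z)-5-{[(tert-butyldimethylsilyl)oxy]methyl}-9-methylcyclodeca-4,8-dien-2-yn-1-one
Conditions: MnO2 (activated, 20 equiv), CH2Cl2, rt
Reagents that add atoms: none
Why: MnO2 oxidises the propargylic alcohol to the ynone under neutral heterogeneous conditions and erases the uncontrolled C8 centre.

Step 12
Reactants: 16
Product: 17 (1S,4E,8Z)-5-{[(tert-butyldimethylsilyl)oxy]methyl}-9-methylcyclodeca-4,8-dien-2-yn-1-ol
Conditions: Ru[(S,S)-TsDPEN](p-cymene) (3 mol %), i-PrOH, rt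
Reagents that add atoms: none
Why: Noyori asymmetric transfer hydrogenation of an alkynyl ketone, in which the alkynyl group plays the part of the aryl group of an aryl ketone, should give the (S)-carbinol with the (S,S)-ligand; this sets C8.

Step 13
Reactants: 17
Product: 18 (1S,2Z,4E,8Z)-5-{[(tert-butyldimethylsilyl)oxy]methyl}-9-methylcyclodeca-2,4,8-trien-1-ol (all three ring double bonds cis within the ring)
Conditions: Zn dust activated with Cu(OAc)2 and AgNO3, MeOH/H2O 1:1, 40 °C
Reagents that add atoms: none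
Why: Zinc (copper/silver couple) reduction of the conjugated, hydroxyl-activated triple bond is cis-selective and should stop at the diene, giving the cis C6=C7 bond and thus the cis,cis-1,3-diene inside ring A.

Step 14
Reactants: 18; 19 2-bromoprop-2-enoic acid
Product: 22 (3aR,4S,6Z,10E,11aR)-10-{[(tert-butyldimethylsilyl)oxy]methyl}-4-hydroxy-6-methyl-3-methylidene-3a,4,5,8,9,11a-hexahydrocyclodeca[b]furan-2(3H)-one, via vinylpalladium bromide 20 (not isolated), via allylpalladium bromide 21 (not isolated)
Conditions: Pd(OAc)2 (10 mol %), PPh3 (20 mol %), n-Bu4NCl (1.5 equiv), KOAc (3 equiv), DMF, 60 °C; 19 (2 equiv) added over 3 h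
Reagents that add atoms: none
Why: Zerovalent palladium inserts into the C–Br bond of 19 to give the vinylpalladium 20, which adds syn across C6=C7 of the ring-A diene with carbon going to the less substituted terminus C7 and the metal to C6, where it is held as the C6–C5–C4 allyl complex 21, and the C12 carboxylate then attacks C6 and releases the catalyst, so that the C7–C11 and C6–O bonds of a formal (3+2) annulation are made in one operation. The closest known reaction type is the Larock palladium-catalysed heteroannulation of 1,3-dienes with vinylic or aryl halides that carry a carboxylic acid. Ring B closes by 5-exo attack of oxygen on the C6 allyl terminus, the alternative terminus C4 being fully substituted and reachable only through a seven-membered ring. C7 is set by substrate control: in 18 the C8–H bond lies in the plane of the cis C6=C7 bond to avoid A(1,3) strain with C5, the ring chain from C9 shields one face and the C8 hydroxyl sits on the open face, so the hydroxyl-guided vinylpalladium should add there and give 7R, with C11 trans to O8 in the ring-A drawing. C6 is set by attack of the tethered carboxylate anti to palladium (chloride and PPh3 keep the carboxylate off the metal), which together with the syn carbopalladation amounts to anti addition across the cis olefin and gives the trans-fused lactone (6R, O6 cis to O8), while C3 stays anti on the allyl unit so that C4=C5 remains cis in ring A. The step needs chemoselectivity for the diene over the trisubstituted C1=C10 olefin, which is inert to insertion here, and it needs trans fusion, which the ten-membered ring allows (unlike six-membered dienes) and which reversible ionisation of the allylic lactone by zerovalent palladium should reinforce.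

Step 15
Reactants: 22
Product: 23 (3S,3aR,4S,6Z,10E,11aR)-10-{[(tert-butyldimethylsilyl)oxy]methyl}-4-hydroxy-3,6-dimethyl-3a,4,5,8,9,11a-hexahydrocyclodeca[b]furan-2(3H)-one
Conditions: NaBH4, MeOH, 0 °C
Reagents that add atoms: none
Why: NaBH4 in MeOH adds hydride to C13 of the α-methylene lactone (conjugate reduction), and the lactone enolate is protonated and equilibrated by methoxide to the more stable C11 epimer with the methyl trans to the C7–C8 bond (11S), the usual outcome for 6,12-germacranolides.

Step 16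
Reactants: 24 ethyl 2-(hydroxymethyl)prop-2-enoate
Product: 25 ethyl 2-{[(tert-butyldimethylsilyl)oxy]methyl}prop-2-enoate
Conditions: TBSCl, imidazole, CH2Cl2, rt
Reagents that add atoms: tert-butyldimethylsilyl chloride, CC(C)(C)[Si](C)(C)Cl
Why: Standard silylation of the primary allylic alcohol.

Step 17
Reactants: 25
Product: 26 2-{[(tert-butyldimethylsilyl)oxy]methyl}prop-2-enoic acid
Conditions: LiOH, THF/H2O, 0 °C → rt; then 1 M HCl to pH 3
Reagents that add atoms: lithium hydroxide, [Li+].[OH-]
Why: Saponification of the ethyl ester at low temperature, where hydroxide attacks the ester carbonyl faster than the hindered β-position of the 2-substituted acrylate, gives the acid after acidification.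

Step 18
Reactants: 23; 26
Product: 27 (3S,3aR,4S,6Z,10E,11aR)-10-{[(tert-butyldimethylsilyl)oxy]methyl}-3,6-dimethyl-2-oxo-2,3,3a,4,5,8,9,11a-octahydrocyclodeca[b]furan-4-yl 2-{[(tert-butyldimethylsilyl)oxy]methyl}prop-2-enoate
Conditions: DCC, DMAP (20 mol %), CH2Cl2, 0 °C → rt
Reagents that add atoms: none
Why: Steglich esterification (DCC activation, DMAP acyl transfer) acylates the only free hydroxyl (O8) without touching C8, so its configuration is retained.

Step 19
Reactants: 27
Product: 28 (3S,3aR,4S,6Z,10E,11aR)-10-(hydroxymethyl)-3,6-dimethyl-2-oxo-2,3,3a,4,5,8,9,11a-octahydrocyclodeca[b]furan-4-yl 2-(hydroxymethyl)prop-2-enoate (target)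
Conditions: HF·pyridine, THF/pyridine, 0 °C → rt
Reagents that add atoms: none
Why: Fluoride-mediated cleavage of both primary TBS ethers under buffered, weakly acidic conditions should spare the two esters, the lactone and the allylic alcohol and give the target.

**Compound list**

1 | triethyl phosphonoacetate | CCOC(=O)CP(=O)(OCC)OCC | starting material
2 | 2-(2-bromoethyl)-1,3-dioxolane | BrCCC1OCCO1 | starting material
3 | ethyl 2-(diethoxyphosphoryl)-4-(1,3-dioxolan-2-yl)butanoate (racemic) | CCOC(=O)C(CCC1OCCO1)P(=O)(OCC)OCC | intermediate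
4 | 3-(trimethylsilyl)prop-2-ynal | C[Si](C)(C)C#CC=O | starting material
5 | ethyl (2E)-2-[2-(1,3-dioxolan-2-yl)ethyl]-5-(trimethylsilyl)pent-2-en-4-ynoate | CCOC(=O)/C(CCC1OCCO1)=C/C#C[Si](C)(C)C | intermediate
6 | (2E)-2-[2-(1,3-dioxolan-2-yl)ethyl]-5-(trimethylsilyl)pent-2-en-4-yn-1-ol | OC/C(CCC1OCCO1)=C/C#C[Si](C)(C)C | intermediate
7 | tert-butyl{[(2E)-2-[2-(1,3-dioxolan-2-yl)ethyl]-5-(trimethylsilyl)pent-2-en-4-yn-1-yl]oxy}dimethylsilane | CC(C)(C)[Si](C)(C)OC/C(CCC1OCCO1)=C/C#C[Si](C)(C)C | intermediate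
8 | (4E)-4-{[(tert-butyldimethylsilyl)oxy]methyl}-7-(trimethylsilyl)hept-4-en-6-ynal | CC(C)(C)[Si](C)(C)OC/C(CCC=O)=C/C#C[Si](C)(C)C | intermediate
9 | [(3E,7Z)-4-{[(tert-butyldimethylsilyl)oxy]methyl}-8-iodonona-3,7-dien-1-yn-1-yl]trimethylsilane | C/C(I)=C/CC/C(CO[Si](C)(C)C(C)(C)C)=C\C#C[Si](C)(C)C | intermediate
10 | alkenyllithium (8-lithio analogue of 9) | C/C([Li])=C/CC/C(CO[Si](C)(C)C(C)(C)C)=C\C#C[Si](C)(C)C | intermediate
11 | (3Z,7E)-7-{[(tert-butyldimethylsilyl)oxy]methyl}-3-methyl-10-(trimethylsilyl)deca-3,7-dien-9-yn-1-ol | C/C(CCO)=C/CC/C(CO[Si](C)(C)C(C)(C)C)=C\C#C[Si](C)(C)C | intermediate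
12 | (3Z,7E)-7-{[(tert-butyldimethylsilyl)oxy]methyl}-10-iodo-3-methyldeca-3,7-dien-9-yn-1-ol | C/C(CCO)=C/CC/C(CO[Si](C)(C)C(C)(C)C)=C\C#CI | intermediate
13 | (3Z,7E)-7-{[(tert-butyldimethylsilyl)oxy]methyl}-10-iodo-3-methyldeca-3,7-dien-9-ynal | C/C(CC=O)=C/CC/C(CO[Si](C)(C)C(C)(C)C)=C\C#CI | intermediate
14 | alkynylchromium dichloride derived from 13 | C/C(CC=O)=C/CC/C(CO[Si](C)(C)C(C)(C)C)=C\C#C[Cr](Cl)Cl | intermediate
15 | rac-(4E,8Z)-5-{[(tert-butyldimethylsilyl)oxy]methyl}-9-methylcyclodeca-4,8-dien-2-yn-1-ol | C1/C(CO[Si](C)(C)C(C)(C)C)=C\C#CC(O)C/C(C)=C\C1 | intermediate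
16 | (4E,8Z)-5-{[(tert-butyldimethylsilyl)oxy]methyl}-9-methylcyclodeca-4,8-dien-2-yn-1-one | C1/C(CO[Si](C)(C)C(C)(C)C)=C\C#CC(=O)C/C(C)=C\C1 | intermediate
17 | (1S,4E,8Z)-5-{[(tert-butyldimethylsilyl)oxy]methyl}-9-methylcyclodeca-4,8-dien-2-yn-1-ol | C1/C(CO[Si](C)(C)C(C)(C)C)=C\C#C[C@@H](O)C/C(C)=C\C1 | intermediate
18 | (1S,2Z,4E,8Z)-5-{[(tert-butyldimethylsilyl)oxy]methyl}-9-methylcyclodeca-2,4,8-trien-1-ol | C1/C(CO[Si](C)(C)C(C)(C)C)=C\C=C/[C@@H](O)C/C(C)=C\C1 | intermediate
19 | 2-bromoprop-2-enoic acid | C=C(Br)C(=O)O | starting material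
20 | (1-carboxyethenyl)palladium bromide (ligands omitted) | C=C([Pd]Br)C(=O)O | intermediate
21 | allylpalladium bromide drawn in its C6-bound form (ligands omitted) | O[C@H]1C/C(C)=C\CC/C(CO[Si](C)(C)C(C)(C)C)=C\[C@H]([Pd]Br)[C@@H]1C(=C)C(=O)O | intermediate
22 | (3aR,4S,6Z,10E,11aR)-10-{[(tert-butyldimethylsilyl)oxy]methyl}-4-hydroxy-6-methyl-3-methylidene-3a,4,5,8,9,11a-hexahydrocyclodeca[b]furan-2(3H)-one | O[C@H]1C/C(C)=C\CC/C(CO[Si](C)(C)C(C)(C)C)=C\[C@H]2OC(=O)C(=C)[C@H]12 | intermediate
23 | (3S,3aR,4S,6Z,10E,11aR)-10-{[(tert-butyldimethylsilyl)oxy]methyl}-4-hydroxy-3,6-dimethyl-3a,4,5,8,9,11a-hexahydrocyclodeca[b]furan-2(3H)-one | O[C@H]1C/C(C)=C\CC/C(CO[Si](C)(C)C(C)(C)C)=C\[C@H]2OC(=O)[C@@H](C)[C@H]12 | intermediate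
24 | ethyl 2-(hydroxymethyl)prop-2-enoate | C=C(CO)C(=O)OCC | starting material
25 | ethyl 2-{[(tert-butyldimethylsilyl)oxy]methyl}prop-2-enoate | C=C(CO[Si](C)(C)C(C)(C)C)C(=O)OCC | intermediate
26 | 2-{[(tert-butyldimethylsilyl)oxy]methyl}prop-2-enoic acid | C=C(CO[Si](C)(C)C(C)(C)C)C(=O)O | intermediate
27 | (3S,3aR,4S,6Z,10E,11aR)-10-{[(tert-butyldimethylsilyl)oxy]methyl}-3,6-dimethyl-2-oxo-2,3,3a,4,5,8,9,11a-octahydrocyclodeca[b]furan-4-yl 2-{[(tert-butyldimethylsilyl)oxy]methyl}prop-2-enoate | C=C(CO[Si](C)(C)C(C)(C)C)C(=O)O[C@H]1C/C(C)=C\CC/C(CO[Si](C)(C)C(C)(C)C)=C\[C@H]2OC(=O)[C@@H](C)[C@H]12 | intermediate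
28 | (3S,3aR,4S,6Z,10E,11aR)-10-(hydroxymethyl)-3,6-dimethyl-2-oxo-2,3,3a,4,5,8,9,11a-octahydrocyclodeca[b]furan-4-yl 2-(hydroxymethyl)prop-2-enoate | C=C(CO)C(=O)O[C@H]1C/C(C)=C\CC/C(CO)=C\[C@H]2OC(=O)[C@@H](C)[C@H]12 | target

**Step count and risks**

Total step count: 19. Longest linear sequence: 17 (steps 1–15, 18, 19); steps 16 and 17 prepare the side-chain acid.

The three steps most likely to fail:

First, step 14 (the key step). What may go wrong is carbopalladation on the wrong face of C6=C7, closure to the cis-fused lactone by carbon–oxygen bond formation on the metal, or β-hydride loss from the allyl complex to a triene acid. The fallback sets out from 18 and comes back to the route at 23. It is an oxidative free-radical lactone annulation with trivalent manganese: Mn(OAc)3·2H2O (2.2 equiv) and methylmalonic acid in AcOH/KOAc at 45 °C generate the methylmalonyl radical, which adds to C7 of the diene; the allyl radical is oxidised to the cation and a carboxyl group closes on C6. This should give (3aR,4S,6Z,10E,11aR)-10-{[(tert-butyldimethylsilyl)oxy]methyl}-4-hydroxy-3,6-dimethyl-2-oxo-2,3,3a,4,5,8,9,11a-octahydrocyclodeca[b]furan-3-carboxylic acid F1. Heating F1 in wet DMSO at 110 °C decarboxylates it, and DBU equilibrates C11 to the 3S methyl epimer, which is 23; steps 14 and 15 are both replaced.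

Second, step 10. Intermolecular coupling to oligomers may outrun closure of the ten-membered enyne ring, or the β,γ-unsaturated aldehyde may isomerise before it is trapped. The fallback sets out from 12 and comes back at 18; it reduces the triple bond before ring closure, so that a cis,cis-diene pre-bends the chain and an alkenylchromium rather than a linear alkynylchromium closes the ring. Diimide (2-nitrobenzenesulfonylhydrazide, Et3N, THF/i-PrOH) should give (3Z,7E,9Z)-7-{[(tert-butyldimethylsilyl)oxy]methyl}-10-iodo-3-methyldeca-3,7,9-trien-1-ol F2. Dess–Martin oxidation gives (3Z,7E,9Z)-7-{[(tert-butyldimethylsilyl)oxy]methyl}-10-iodo-3-methyldeca-3,7,9-trienal F3. CrCl2/NiCl2 in DMSO at high dilution closes the ring to rac-(2Z,4E,8Z)-5-{[(tert-butyldimethylsilyl)oxy]methyl}-9-methylcyclodeca-2,4,8-trien-1-ol F4. MnO2 gives (2Z,4E,8Z)-5-{[(tert-butyldimethylsilyl)oxy]methyl}-9-methylcyclodeca-2,4,8-trien-1-one F5. Corey–Bakshi–Shibata reduction with (R)-2-methyl-CBS-oxazaborolidine and catecholborane at −78 °C, the dienyl group acting as the large substituent, should then give 18; steps 9–13 are replaced.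

Third, step 15. Under the methoxide generated from NaBH4 the free C8 alkoxide may attack C12 and move the lactone from O6 to O8, and C11 may be protonated to a mixture of epimers. The fallback sets out from 22 and comes back at 23; it masks the hydroxyl and reduces under neutral conditions. TESCl and imidazole give (3aS,4S,6Z,10E,11aR)-10-{[(tert-butyldimethylsilyl)oxy]methyl}-6-methyl-3-methylidene-4-[(triethylsilyl)oxy]-3a,4,5,8,9,11a-hexahydrocyclodeca[b]furan-2(3H)-one F6. Conjugate reduction with the copper hydride [(Ph3P)CuH]6 (toluene, rt) followed by DBU equilibration should give (3S,3aS,4S,6Z,10E,11aR)-10-{[(tert-butyldimethylsilyl)oxy]methyl}-3,6-dimethyl-4-[(triethylsilyl)oxy]-3a,4,5,8,9,11a-hexahydrocyclodeca[b]furan-2(3H)-one F7. PPTS in MeOH at 0 °C then removes the triethylsilyl group selectively to give 23.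

**Further compounds**

F1 | step 14 | (3aR,4S,6Z,10E,11aR)-10-{[(tert-butyldimethylsilyl)oxy]methyl}-4-hydroxy-3,6-dimethyl-2-oxo-2,3,3a,4,5,8,9,11a-octahydrocyclodeca[b]furan-3-carboxylic acid (C3 epimers) | O[C@H]1C/C(C)=C\CC/C(CO[Si](C)(C)C(C)(C)C)=C\[C@H]2OC(=O)C(C)(C(=O)O)[C@H]12
F2 | step 10 | (3Z,7E,9Z)-7-{[(tert-butyldimethylsilyl)oxy]methyl}-10-iodo-3-methyldeca-3,7,9-trien-1-ol | C/C(CCO)=C/CC/C(CO[Si](C)(C)C(C)(C)C)=C\C=C/I
F3 | step 10 | (3Z,7E,9Z)-7-{[(tert-butyldimethylsilyl)oxy]methyl}-10-iodo-3-methyldeca-3,7,9-trienal | C/C(CC=O)=C/CC/C(CO[Si](C)(C)C(C)(C)C)=C\C=C/I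
F4 | step 10 | rac-(2Z,4E,8Z)-5-{[(tert-butyldimethylsilyl)oxy]methyl}-9-methylcyclodeca-2,4,8-trien-1-ol | C1/C(CO[Si](C)(C)C(C)(C)C)=C\C=C/C(O)C/C(C)=C\C1
F5 | step 10 | (2Z,4E,8Z)-5-{[(tert-butyldimethylsilyl)oxy]methyl}-9-methylcyclodeca-2,4,8-trien-1-one | C1/C(CO[Si](C)(C)C(C)(C)C)=C\C=C/C(=O)C/C(C)=C\C1
F6 | step 15 | (3aS,4S,6Z,10E,11aR)-10-{[(tert-butyldimethylsilyl)oxy]methyl}-6-methyl-3-methylidene-4-[(triethylsilyl)oxy]-3a,4,5,8,9,11a-hexahydrocyclodeca[b]furan-2(3H)-one | CC[Si](CC)(CC)O[C@H]1C/C(C)=C\CC/C(CO[Si](C)(C)C(C)(C)C)=C\[C@H]2OC(=O)C(=C)[C@H]12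
F7 | step 15 | (3S,3aS,4S,6Z,10E,11aR)-10-{[(tert-butyldimethylsilyl)oxy]methyl}-3,6-dimethyl-4-[(triethylsilyl)oxy]-3a,4,5,8,9,11a-hexahydrocyclodeca[b]furan-2(3H)-one | CC[Si](CC)(CC)O[C@H]1C/C(C)=C\CC/C(CO[Si](C)(C)C(C)(C)C)=C\[C@H]2OC(=O)[C@@H](C)[C@H]12
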